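## The problem

The target, 2,3,5-tribromo-6-(2-bromophenoxy)phenol, is an achiral diaryl ether, so every difficulty is regiochemical or chemoselective and no stereocenter has to be set. Ring A is pentasubstituted, with OH at C1, bromine at C2, C3 and C5, the only hydrogen at C4 and the ether oxygen at C6, while ring B carries the ether oxygen at C1' and bromine at C2'. The ether oxygen is therefore flanked by OH and Br on ring A and by Br on ring B, which makes direct arylation of the electron-poor phenoxide unattractive. The ring A bromines sit ortho and para to the ether oxygen, whereas the position para to the free hydroxyl is C–H, a pattern most simply obtained by brominating while the ether oxygen is still a free OH and the other oxygen is masked. Four aryl bromides rule out alkyllithiums, dissolving metals, strongly basic lithium dialkylamides (the ring A C–H lies between two bromines) and low-valent copper, nickel or palladium at any late stage. The C1 hydroxyl needs a protecting group that survives bromine, base and prolonged heating, and a methyl ether does. The feature that opens the route is ring B itself: C3' to C6' are four contiguous unsubstituted CH carbons, which map onto C3 to C6 of 2H-pyran-2-one, and C1'/C2' are a two-carbon unit bearing oxygen and a group exchangeable for bromine, which is an alkyne.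

## Retrosynthesis

**Target 12 to methyl ether 10.** The O–H of ring A is traced back to an O–CH3 bond. Methyl is chosen over benzyl, silyl or acetal groups because it tolerates Br2, KN(SiMe3)2, a hypervalent iodine reagent and about 180 °C. BBr3 removes it by way of aryloxyborane 11 without touching aryl bromides or the diaryl ether. The methoxy group also serves the first step, where its twisted, weakly donating oxygen leaves the neighbouring free OH in control.

**Methyl ether 10 to arylsilane 9.** The C2'–Br bond is exchanged for C2'–Si. Brominating a plain phenyl ether would go para to oxygen; an ipso substitution at silicon puts bromine at the one carbon that was marked when the ring was made. The forward step must favour ipso attack over attack at C4' of ring B.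

**Arylsilane 9 to alkynyl ether 6 and pyranone 7 (key disconnection).** The bonds C1'–C6' and C2'–C3' of ring B are cut, which removes the whole ring and leaves the ether oxygen on an sp carbon. The neighbouring cut, through the C6–O–C1' ether bond, would require arylation of a doubly ortho-substituted, weakly nucleophilic phenoxide with an ortho-bromoaryl electrophile. That would mean copper catalysis, which endangers four C–Br bonds, or a substitution that needs an activating group and later functional-group exchange. The cycloaddition passes through bicyclic lactone 8, loses CO2 and aromatises on its own, and poses no regiochemical question because 7 is unsubstituted. The forward reaction has to be a thermal [4+2] addition that the aryl bromides and the alkynyl ether survive.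

**Alkynyl ether 6 to phenol 2 and iodonium salt 3.** The O–C(sp) bond is cut. An sp carbon has no ortho substituents, so the steric problem shrinks to the ring A side alone. The established way to such ethers, a dichlorovinyl ether treated with butyllithium, would exchange the aryl bromines. The alkynyl iodonium salt instead acts as an electrophilic alkyne toward the preformed phenoxide 4 and reaches 6 through carbene 5 under non-reducing, weakly basic conditions. The forward step asks for oxygen–carbon bond formation at a hindered phenoxide and a clean 1,2-silyl shift.

**Phenol 2 to phenol 1.** The C4–Br and C6–Br bonds are cut. In 1 the free hydroxyl is the future ether oxygen, so its ortho and para positions are exactly the two that need bromine, and the third bromine is already in place next to the methoxy group. The forward step asks only that bromination stop after two equivalents.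

## Roads not taken

**Alternative 1: enzymatic cis-dihydroxylation of 1,3-dibromobenzene A1, aromatised late.** The cut removes both C–O bonds of ring A. Toluene dioxygenase in whole cells of E. coli JM109 (pDTG601) would cis-dihydroxylate the C4–C5 bond of arene A1 and give (1S,2S)-3,5-dibromocyclohexa-3,5-diene-1,2-diol A2.
- Merits: one operation from the very cheap arene A1 places two oxygens and two bromines in the correct mutual positions, with no protecting group and no regiochemical doubt. In this respect it is better than the chosen plan, which needs the less common phenol 1 and a directed bromination.
- Weak points: the enantioselectivity of the enzyme is spent on an achiral target. The two secondary hydroxyls of diol A2 must be told apart, and the one next to the vinyl bromide must be arylated with a 2-bromophenyl group, which brings back the hindered C–O bond formation. Diol A2 dehydrates readily to a phenol, which would lose one of the two oxygens, so aromatisation has to be an oxidation. The aromatised intermediate 3,5-dibromo-2-(2-bromophenoxy)phenol A3 then needs its last bromine ortho to the free OH while the para position stays C–H. The para carbon of A3 is shielded by two bromines, but it is still the site a phenol normally prefers, so this selectivity is not secured.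
- Comparison: the chosen plan sets against the elegant first step a bromination whose outcome is dictated by the substrate and an ether oxygen that is in place before ring B exists.

**Alternative 2: ring A from 3,5-dibromo-2H-pyran-2-one A4 and a dioxygenated alkene.** The cut is through C5–C6 and C1–C2 of ring A. Pyranone A4 and (Z)-2-(2-bromophenoxy)ethenyl acetate A5 would combine by Diels–Alder addition and decarboxylation to give racemic cis-3,5-dibromo-6-(2-bromophenoxy)cyclohexa-2,4-dien-1-yl acetate A6.
- Merits: the diaryl ether is carried in on dienophile A5, and A4 is a reactive ambiphilic diene that adds to alkenes well below the temperature needed for the parent pyranone 7. The milder cycloaddition is a real advantage over the chosen plan.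
- Weak points: alkene A5 bears two similar oxygen substituents, so the orientation that places the aryloxy carbon next to C–Br is not secured. Alkene adducts of pyranones hold their carboxylate bridge more firmly than alkyne adducts. Diene A6 is one elimination of its acetate or its aryloxy group away from an arene that has lost a needed oxygen, so aromatisation must be a dehydrogenation in competition with elimination. After that the route arrives at A3 and meets the same uncertain final bromination as alternative 1.
- Comparison: the chosen plan uses the same pyranone logic on the ring that has no oxygen to lose. The alkyne adduct aromatises by decarboxylation alone and regiochemistry does not arise; the price is a hotter cycloaddition.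

**Alternative 3: aryne aryloxy-bromination.** The cut is through the C1'–O and C2'–Br bonds of ring B. CsF would release benzyne A8 from 2-(trimethylsilyl)phenyl trifluoromethanesulfonate A7. Phenoxide 4 would add at one carbon of A8 and the resulting aryl anion would take bromine from bromopentafluorobenzene A9, giving 1,2,5-tribromo-4-(2-bromophenoxy)-3-methoxybenzene A10, which is the same compound as 10.
- Merits: it is the shortest road, reaching the methyl ether in one step from phenol 2 with the commercial reagents A7 and A9, two steps fewer than the chosen plan. The ortho relationship is guaranteed by the aryne.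
- Weak points: the 2-aryloxyphenyl anion is far more easily protonated than brominated, and the by-product 1,2,5-tribromo-3-methoxy-4-phenoxybenzene A11 differs from A10 by one bromine and would be hard to remove. The hindered, weakly nucleophilic phenoxide 4 adds slowly to A8. It can also attack A9 by nucleophilic aromatic substitution, and the aryl anion can abstract bromine from ring A instead.
- Comparison: the chosen plan gives up brevity for a two-component ring construction in which the future C–Br carbon is fixed by a C–Si bond. The failure products of its ipso substitution differ from the desired bromide by a trimethylsilyl group or by a second ring B bromine and should be easier to separate than A11.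

Key step: step 3

Assumption: phenol 1, iodonium salt 3 and pyranone 7 are taken as purchasable; bicyclic lactone 8 forms as a racemate and one enantiomer is drawn in its SMILES.

## Route

Step 1
Reactants: 1 3-bromo-2-methoxyphenol
Product: 2 3,4,6-tribromo-2-methoxyphenol
Conditions: Br2 (2.1 equiv), CH2Cl2, 0 °C to rt
Reagents that add atoms: bromine, BrBr
Why: Electrophilic aromatic bromination directed by the free hydroxyl to its para (C4) and ortho (C6) positions; the methoxy group, twisted out of plane between OH and Br, activates C5 only weakly, so two equivalents should stop at the tribromide.

Step 2
Reactants: 2 3,4,6-tribromo-2-methoxyphenol; 3 phenyl[(trimethylsilyl)ethynyl]iodonium trifluoromethanesulfonate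
Product: 6 trimethyl[(3,4,6-tribromo-2-methoxyphenoxy)ethynyl]silane, via potassium phenoxide 4 (not isolated), via alkylidene carbene 5 (not isolated)
Conditions: KN(SiMe3)2 (1.0 equiv), toluene, 0 °C; then 3 (1.2 equiv), 0 °C to rt
Reagents that add atoms: none
Why: Proposed new method: phenoxide 4 should add to the silyl-bearing β-carbon of the alkynyl iodonium ion of 3, iodobenzene should leave to give alkylidene carbene 5, and a 1,2-shift of silicon should deliver alkynyl ether 6; both ortho positions of 4 are blocked, so the carbene has no aryl C–H bond for the 1,5-insertion that leads phenoxides to benzofurans, and silyl migration is the fastest exit; the closest known reaction type is the N-alkynylation of amide and sulfonamide anions with this same iodonium salt to give silyl ynamides, which runs through the same carbene and silyl shift.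

Step 3
Reactants: 6 trimethyl[(3,4,6-tribromo-2-methoxyphenoxy)ethynyl]silane; 7 2H-pyran-2-one
Product: 9 trimethyl[2-(3,4,6-tribromo-2-methoxyphenoxy)phenyl]silane, via bicyclic lactone 8 (not isolated)
Conditions: 7 (4 equiv), BHT (cat.), mesitylene, sealed tube, 180 °C
Reagents that add atoms: none
Why: This is a Diels–Alder/retro-Diels–Alder benzannulation: the diene of 7 (C3 to C6) adds across the triple bond of 6 to give bicyclic lactone 8, whose CO2 bridge is lost by cycloreversion at the reaction temperature to leave benzene 9. The closest known reaction type is the thermal union of 2H-pyran-2-one with silylalkynes to give ortho-silylated benzenes, and of pyranones with ynamines and alkynyl ethers. Ring B closes as a six-membered carbocycle by an intermolecular [4+2] cycloaddition that joins pyranone C3 and C6 to the two alkyne carbons, followed by aromatisation; it is not the cyclisation of a chain, so no Baldwin mode applies. No stereocenter survives: the two bridgehead centers of 8 are tied to each other by the bicycle, form as a racemate and vanish with CO2. The pyranone is an electron-poor diene with an electrophilic terminus at C6 and the oxygen-substituted alkyne is polarised toward its silyl-bearing carbon, so the pairing is of the inverse-demand kind and should need less forcing than a bis-silyl alkyne. Regiochemistry is not at issue because 7 is unsubstituted and both orientations of 6 converge on 9. The selectivity needed is chemoselectivity: the alkyne is the only dienophile in 6, the aryl bromides have no thermal pathway without a metal, and the aryl alkynyl ether has no β-hydrogen for retro-ene loss of a ketene and no free ortho position on ring A. An excess of 7 and a radical inhibitor compensate for thermal self-condensation of the pyranone.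

Step 4
Reactants: 9 trimethyl[2-(3,4,6-tribromo-2-methoxyphenoxy)phenyl]silane
Product: 10 1,2,5-tribromo-4-(2-bromophenoxy)-3-methoxybenzene
Conditions: Br2 (1.05 equiv), CH2Cl2, −78 °C to 0 °C
Reagents that add atoms: bromine, BrBr
Why: Electrophilic ipso-bromodesilylation: attack at the silicon-bearing carbon, which is also ortho to the ether oxygen, gives a cation stabilised by the β-silicon effect that loses Me3SiBr; ring A is deactivated by three bromines and its only C–H lies between two of them, and one equivalent at low temperature limits substitution para to oxygen on ring B.

Step 5
Reactants: 10 1,2,5-tribromo-4-(2-bromophenoxy)-3-methoxybenzene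
Product: 12 2,3,5-tribromo-6-(2-bromophenoxy)phenol, via aryloxydibromoborane 11 (not isolated)
Conditions: BBr3 (3 equiv), CH2Cl2, −78 °C to rt; then H2O
Reagents that add atoms: none
Why: Lewis-acid cleavage of an aryl methyl ether: BBr3 binds the methoxy oxygen, bromide removes the methyl group by SN2 to give aryloxyborane 11, and water frees phenol 12; diaryl ethers and aryl bromides are inert to BBr3.

## Compound list

1 | 3-bromo-2-methoxyphenol | COc1c(O)cccc1Br | starting material
2 | 3,4,6-tribromo-2-methoxyphenol | COc1c(O)c(Br)cc(Br)c1Br | intermediate
3 | phenyl[(trimethylsilyl)ethynyl]iodonium trifluoromethanesulfonate | C[Si](C)(C)C#C[I+]c1ccccc1.[O-]S(=O)(=O)C(F)(F)F | starting material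
4 | potassium 3,4,6-tribromo-2-methoxyphenolate | COc1c([O-])c(Br)cc(Br)c1Br.[K+] | intermediate
5 | 2-(3,4,6-tribromo-2-methoxyphenoxy)-2-(trimethylsilyl)ethenylidene (alkylidene carbene) | COc1c(Br)c(Br)cc(Br)c1OC(=[C])[Si](C)(C)C | intermediate
6 | trimethyl[(3,4,6-tribromo-2-methoxyphenoxy)ethynyl]silane | COc1c(Br)c(Br)cc(Br)c1OC#C[Si](C)(C)C | intermediate
7 | 2H-pyran-2-one | O=C1C=CC=CO1 | starting material
8 | 5-(3,4,6-tribromo-2-methoxyphenoxy)-6-(trimethylsilyl)-2-oxabicyclo[2.2.2]octa-5,7-dien-3-one (racemic, one enantiomer drawn) | O=C1O[C@@H]2C=C[C@H]1C(Oc3c(Br)cc(Br)c(Br)c3OC)=C2[Si](C)(C)C | intermediate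
9 | trimethyl[2-(3,4,6-tribromo-2-methoxyphenoxy)phenyl]silane | COc1c(Br)c(Br)cc(Br)c1Oc1ccccc1[Si](C)(C)C | intermediate
10 | 1,2,5-tribromo-4-(2-bromophenoxy)-3-methoxybenzene | COc1c(Br)c(Br)cc(Br)c1Oc1ccccc1Br | intermediate
11 | dibromo[2,3,5-tribromo-6-(2-bromophenoxy)phenoxy]borane | BrB(Br)Oc1c(Br)c(Br)cc(Br)c1Oc1ccccc1Br | intermediate
12 | 2,3,5-tribromo-6-(2-bromophenoxy)phenol | Oc1c(Br)c(Br)cc(Br)c1Oc1ccccc1Br | target

## Step count and risk

Total steps: 5. Longest linear sequence: 5 steps, from 1 to 12.

**Step 2 (proposed new method).** The most likely failures are three:
- attack of the hindered, weakly nucleophilic phenoxide at silicon or at the trivalent iodine centre instead of the β-carbon, which would lead to desilylation or to transfer of the phenyl group;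
- decomposition of the iodonium salt before addition occurs;
- hydration of the alkynyl ether during isolation.

The fallback uses known chemistry, sets out from 2 and comes back at 6, at the cost of five extra steps. Williamson alkylation of 2 with 1,2-dibromoethane (K2CO3, DMF) should give 1,2,5-tribromo-4-(2-bromoethoxy)-3-methoxybenzene F1. E2 elimination with KOtBu in THF should give the aryl vinyl ether 1,2,5-tribromo-4-(ethenyloxy)-3-methoxybenzene F2. Addition of Br2 at −78 °C should give 1,2,5-tribromo-4-(1,2-dibromoethoxy)-3-methoxybenzene F3. Dehydrobromination with DBU should give mainly 1,2,5-tribromo-4-[(Z)-2-bromoethenyloxy]-3-methoxybenzene F4, and anti-elimination with KOtBu should give 1,2,5-tribromo-4-(ethynyloxy)-3-methoxybenzene F5. Deprotonation of F5 with LiN(SiMe3)2 and silylation with Me3SiCl then returns 6. No reagent in this sequence exchanges aryl bromine or is basic enough to remove the ring A hydrogen.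

**Step 3 (key step).** The cycloaddition may be outrun by thermal self-condensation of the pyranone or by slow degradation of the alkynyl ether, because the tribromoaryloxy group is a weaker donor than an alkoxy group and the dienophile may be too unreactive. The fallback gives up the cycloaddition, sets out from 2 and comes back at 10. Nucleophilic aromatic substitution of 1-fluoro-2-nitrobenzene by 2 (K2CO3, DMF, 100 °C) should give 1,2,5-tribromo-3-methoxy-4-(2-nitrophenoxy)benzene F6. Reduction with Fe and NH4Cl in aqueous ethanol should give 2-(3,4,6-tribromo-2-methoxyphenoxy)aniline F7. Sandmeyer bromination (t-BuONO, CuBr2, MeCN) then gives 10.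

**Step 4.** Bromination para to the ether oxygen on ring B may compete with ipso attack, and protodesilylation by adventitious HBr may remove silicon without introducing bromine. The fallback sets out from 9 and comes back at 12, replacing steps 4 and 5. BBr3 in CH2Cl2 should replace silicon by boron at the ipso carbon in a borodesilylation and cleave the methyl ether in the same flask; hydrolysis should give [2-(3,4,6-tribromo-2-hydroxyphenoxy)phenyl]boronic acid F8. Bromodeboronation with CuBr2 in aqueous methanol at 80 °C then gives 12, with the bromine position fixed by the C–B bond.

## Further compounds

F1 | step 2 | 1,2,5-tribromo-4-(2-bromoethoxy)-3-methoxybenzene | COc1c(Br)c(Br)cc(Br)c1OCCBr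
F2 | step 2 | 1,2,5-tribromo-4-(ethenyloxy)-3-methoxybenzene | COc1c(Br)c(Br)cc(Br)c1OC=C
F3 | step 2 | 1,2,5-tribromo-4-(1,2-dibromoethoxy)-3-methoxybenzene (racemic) | COc1c(Br)c(Br)cc(Br)c1OC(Br)CBr
F4 | step 2 | 1,2,5-tribromo-4-[(Z)-2-bromoethenyloxy]-3-methoxybenzene | COc1c(Br)c(Br)cc(Br)c1O/C=C\Br
F5 | step 2 | 1,2,5-tribromo-4-(ethynyloxy)-3-methoxybenzene | COc1c(Br)c(Br)cc(Br)c1OC#C
F6 | step 3 | 1,2,5-tribromo-3-methoxy-4-(2-nitrophenoxy)benzene | COc1c(Br)c(Br)cc(Br)c1Oc1ccccc1[N+](=O)[O-]
F7 | step 3 | 2-(3,4,6-tribromo-2-methoxyphenoxy)aniline | COc1c(Br)c(Br)cc(Br)c1Oc1ccccc1N
F8 | step 4 | [2-(3,4,6-tribromo-2-hydroxyphenoxy)phenyl]boronic acid | OB(O)c1ccccc1Oc1c(O)c(Br)c(Br)cc1Br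
A1 | alternative 1 | 1,3-dibromobenzene | Brc1cccc(Br)c1
A2 | alternative 1 | (1S,2S)-3,5-dibromocyclohexa-3,5-diene-1,2-diol | O[C@H]1C=C(Br)C=C(Br)[C@H]1O
A3 | alternative 1 | 3,5-dibromo-2-(2-bromophenoxy)phenol | Oc1cc(Br)cc(Br)c1Oc1ccccc1Br
A4 | alternative 2 | 3,5-dibromo-2H-pyran-2-one | O=C1OC=C(Br)C=C1Br
A5 | alternative 2 | (Z)-2-(2-bromophenoxy)ethenyl acetate | CC(=O)O/C=C\Oc1ccccc1Br
A6 | alternative 2 | cis-3,5-dibromo-6-(2-bromophenoxy)cyclohexa-2,4-dien-1-yl acetate (racemic) | CC(=O)O[C@@H]1C=C(Br)C=C(Br)[C@@H]1Oc1ccccc1Br
A7 | alternative 3 | 2-(trimethylsilyl)phenyl trifluoromethanesulfonate | C[Si](C)(C)c1ccccc1OS(=O)(=O)C(F)(F)F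
A8 | alternative 3 | benzyne (cyclohexa-1,3-dien-5-yne) | C1=CC=CC#C1
A9 | alternative 3 | bromopentafluorobenzene | Fc1c(F)c(F)c(Br)c(F)c1F
A10 | alternative 3 | 1,2,5-tribromo-4-(2-bromophenoxy)-3-methoxybenzene | COc1c(Br)c(Br)cc(Br)c1Oc1ccccc1Br
A11 | alternative 3 | 1,2,5-tribromo-3-methoxy-4-phenoxybenzene | COc1c(Br)c(Br)cc(Br)c1Oc1ccccc1
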